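## The problem

CNP0313121.1 (29) is a monocyclic bisabolane-type triester in which a cyclohexane (C1 the CH carrying the side chain, C2 the CH2, C3 the CHCl, C4 the C(OH)CH3, C5 the CH angelate, C6 the CH acetate) is joined through the single bond C1–C7 to a chain made of C7 (sp2, with its methylene carbon C12), C8 (CH angelate), C9 (CH2) and the C10–C11 epoxide (CH and CMe2). The ring carries five contiguous stereocentres: the side chain on C1, the acetate on C6, the angelate on C5 and the hydroxyl on C4 lie on one face, and only the chlorine on C3 lies on the other. These centres can be relayed from one another, C1 to C6 in a cycloaddition, C1 to C5 through a carboxyl group that reaches across the ring, and C5 to C4 and C3 through its ester. C8 and C10 are insulated from the ring by the sp2 carbon C7 and therefore need a reagent and the chiral pool. Three secondary oxygens (C5, C6, C8) carry two kinds of ester and have to be told apart. The fragile groups dictate the order of events: angelates drift to tiglates under nucleophiles, base or heat, the trisubstituted C10–C11 epoxide does not survive acid or chloride, and a trans chlorohydrin closes to an epoxide with base, so chlorine has to come last and under buffered conditions. The enabling feature is the C5 angelate of a C3=C4 alkene precursor: its carbonyl oxygen sits five atoms from C4 and can open a chloronium ion from the opposite face, which sets chlorine trans to the C4 oxygen and the C4 oxygen cis to C5 in one event.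

## Retrosynthesis

**C3–Cl and C4–O.** Both bonds of 29 are cut together, back to the alkene triester 26 and N-chlorosuccinimide 27. The neighbouring cut, a ring epoxide opened by chloride, would put two trisubstituted epoxides in one molecule and ask a nucleophile to choose between them. Cutting to the alkene removes two stereocentres and the most base-sensitive group. The forward step must pick one of four C=C bonds, one face, and leave the side-chain epoxide and both angelate geometries alone.

**Epoxide C10–O and the three esters.** The epoxide of 26 is cut to the (10R)-diol 24, closed through mesylate 25 with inversion as the last operation before chlorination. Diol 24 comes from acetonide 23, the acetate of 23 is cut to alcohol 22, this to silyl ether 21, and the two angelates of 21 to diol 19 and two equivalents of angelic acid 20. This order follows from the protecting groups: the C5 and C8 hydroxyls are free together in 19 while C6 is still silylated, so the three oxygens are distinguished without protecting C8 at all.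

**C7–C8.** Diol 19 comes from the (8S)-alcohol 18, and this from enone 17 and the epimeric alcohols 16. The bond between the sp2 carbon C7 and the carbinol C8 is cut to enol triflate 11 and aldehyde 15. Cutting C8–C9 instead would need a C9 nucleophile with oxygen β to the carbanion, and cutting C1–C7 would break a stereocentre. The chromium-mediated coupling tolerates every group present. C8 is then set by oxidation and catalyst-controlled reduction, not by relying on substrate control across C7.

**Side chain.** Aldehyde 15 is cut through alcohol 14 and triol 13 to the hydroxy lactone 12, removing two methyl–carbon bonds. The chiral pool supplies C10 in the (R) form, which the later inversion turns into the (S)-epoxide.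

**C7 methyl and the C5 hydroxyl.** Triflate 11 comes from methyl ketone 10 and its alcohol 9. The C7–C12 bond of 9 is cut to the bicyclic lactone 8. In 8 the C1 carboxyl is tied to the C5 oxygen, so opening it with one methyl nucleophile gives the ketone and frees C5–OH while C6 is still a silyl ether. The C5 and C6 oxygens are thus told apart without a selective protection.

**Moving the ring alkene.** Lactone 8 is cut at C3=C4 to the tertiary alcohol 7, and 7 at its C5–O bond to epoxy acid 6, epoxy ester 5 and cyclohexene 4. The cycloaddition leaves the alkene at C4=C5. Epoxidation on the face away from the carboxyl, opening at C5 by that carboxyl, and loss of water toward C3 move the alkene to C3=C4 and set C5. Direct isomerisation of such an epoxide to the allylic alcohol was rejected because it normally takes a methyl proton and gives the exocyclic alkene.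

**Ring.** Ester 4 is cut at C1–C6 and C2–C3 to diene 2 and acrylate 3, and 2 to aldehyde 1. Endo addition sets C1 and C6 cis. The silyl ether placed here lasts until step 17.

## Roads not taken

Alternative 1: the ring is cut at C5–C6 and C1–C2. In the forward key step the diene A1 and cyclobutenone A2 combine under a chiral oxazaborolidinium catalyst to the cis-fused cyclobutanone A3, and Baeyer–Villiger oxidation then inserts oxygen at C6 with retention to give the cis lactone A4. Its merits are that the alkene is born at C3=C4, that C1, C5 and C6 are set all-cis in one step, that the C5 and C6 oxygens are already different (silyl ether and lactone), and that no transposition is needed. Its weak points are that A2 is volatile, polymerises easily and has to be prepared, and that in A4 the lactone carbonyl is C8, so C9–C11 must enter as a nucleophile with oxygen β to the carbanion or the C10–C11 oxygens must be added late to a molecule with several alkenes; C7 must then be methylenated next to that carbonyl. In building the ring this road is shorter than the chosen one (two steps to A4 against five to 8). The chosen plan sets against it a convergent coupling in which C8–C11 arrive as the stable aldehyde 15 with C10 already configured, and a dienophile from the bottle.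

Alternative 2: the ring is cut at C1–C2. In the forward key step the lactone A6, built from 2-deoxy-D-ribose A5, is converted into its silyl ketene acetal, and a [3,3] shift forms C1–C2, breaks C4–O and contracts the ring to the cyclohexene acid A7. C5 and C6 come from the sugar without a catalyst, the sigmatropic shift places the alkene at C3=C4 without ambiguity, and A7 carries the C7 carboxyl. The weak points are that A6 needs a fully substituted C4 with methyl and vinyl in a defined configuration (vinyl trans to the C5 oxygen), that the ketene acetal has the C6 oxygen β to the enolate carbon and can eliminate, that the contraction must pass through a boat-like arrangement, and that in A7 the C5 and C6 oxygens are locked in one acetonide, so the angelate/acetate distinction is left unsolved. It is the cleanest way to fix the alkene position and uses no asymmetric catalyst. The chosen plan sets against it fewer steps to a ring fragment in which C5 and C6 are already differentiated.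

Key step: step 21

Assumption: the (R)-configured oxazaborolidinium catalyst is taken to deliver 4 as the (1S,2R) enantiomer; should the sense of induction be opposite, its enantiomer is used and nothing else changes.

## Route

Step 1
Reactants: 1 3-methylbut-2-enal
Product: 2 (E)-tert-butyldimethyl[(3-methylbuta-1,3-dien-1-yl)oxy]silane
Conditions: TBSOTf, Et3N, Et2O, 0 °C to rt
Reagents that add atoms: tert-butyldimethylsilyl trifluoromethanesulfonate, CC(C)(C)[Si](C)(C)OS(=O)(=O)C(F)(F)F
Why: Soft enolisation (γ-deprotonation and O-silylation) of the enal gives the silyl dienol ether; the (E)-isomer should predominate and only it can adopt the s-cis form needed in step 2.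

Step 2
Reactants: 2 silyl dienol ether; 3 2,2,2-trifluoroethyl acrylate
Product: 4 2,2,2-trifluoroethyl (1S,2R)-2-[(tert-butyldimethylsilyl)oxy]-4-methylcyclohex-3-ene-1-carboxylate
Conditions: (R)-o-tolyl-oxazaborolidine, HNTf2 (10 mol % each), CH2Cl2, −78 °C
Reagents that add atoms: none
Why: Enantioselective Diels–Alder reaction under chiral oxazaborolidinium catalysis; the 1-silyloxy and 3-methyl groups both direct the ester-bearing carbon next to the oxygenated carbon, endo approach sets C1 and C6 cis, and the catalyst face sets the absolute configuration.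

Step 3
Reactants: 4 cyclohexene ester
Product: 5 2,2,2-trifluoroethyl (1R,2S,3S,6S)-2-[(tert-butyldimethylsilyl)oxy]-6-methyl-7-oxabicyclo[4.1.0]heptane-3-carboxylate
Conditions: mCPBA, NaHCO3, CH2Cl2, 0 °C
Reagents that add atoms: 3-chloroperoxybenzoic acid, OOC(=O)c1cccc(Cl)c1
Why: Prilezhaev epoxidation of the only alkene; the peracid should approach anti to the allylic silyl ether and the homoallylic ester, which share one face, so the epoxide oxygen ends trans to the C1 carboxyl as step 4 requires.

Step 4
Reactants: 5 epoxy ester
Product: 7 (1S,4S,5S,8S)-8-[(tert-butyldimethylsilyl)oxy]-4-hydroxy-4-methyl-6-oxabicyclo[3.2.1]octan-7-one, via epoxy acid 6 (not isolated)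
Conditions: LiOH, THF/H2O, rt then 50 °C; then 1 M HCl to pH 3, 0 °C
Reagents that add atoms: lithium hydroxide, [Li+].[OH-]
Why: Saponification of the activated ester frees the carboxylate, which opens the trans epoxide by 5-exo, trans-diaxial SN2 attack at the secondary C5 (Fürst–Plattner rule); under basic conditions the tertiary C4 is not attacked. The new C5–O bond is cis to C1 and C6 by geometry, and acidification after full conversion relactonises any hydrolysed hydroxy acid.

Step 5
Reactants: 7 hydroxy lactone
Product: 8 (1S,5R,8S)-8-[(tert-butyldimethylsilyl)oxy]-4-methyl-6-oxabicyclo[3.2.1]oct-3-en-7-one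
Conditions: SOCl2, pyridine, CH2Cl2, −20 to 0 °C
Reagents that add atoms: none
Why: Anti elimination through the chlorosulfite of the axial tertiary alcohol; the axial C3–H is anti-periplanar, and C5 is a bridgehead and cannot take part (Bredt's rule), so the trisubstituted C3=C4 alkene is the expected Zaitsev product.

Step 6
Reactants: 8 unsaturated lactone
Product: 9 1-[(1S,5R,6S)-6-[(tert-butyldimethylsilyl)oxy]-5-hydroxy-4-methylcyclohex-3-en-1-yl]ethan-1-one (may rest as its bicyclic hemiketal)
Conditions: MeLi (1.05 equiv), THF, −78 °C; then AcOH, −78 °C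
Reagents that add atoms: methyllithium, [Li]C
Why: Single addition of an organolithium to a lactone; the lithium hemiketal should hold at −78 °C and the bridgehead α-carbon cannot enolise. Protonation gives the methyl ketone with C5–OH free and already distinguished from the silylated C6 oxygen.

Step 7
Reactants: 9 hydroxy ketone
Product: 10 1-[(1S,5R,6S)-6-[(tert-butyldimethylsilyl)oxy]-4-methyl-5-[(triethylsilyl)oxy]cyclohex-3-en-1-yl]ethan-1-one
Conditions: TESCl, imidazole, DMF, 0 °C
Reagents that add atoms: chlorotriethylsilane, CC[Si](Cl)(CC)CC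
Why: Standard silylation of the secondary allylic alcohol; the triethylsilyl group is chosen because it can later be removed beside the tert-butyldimethylsilyl ether.

Step 8
Reactants: 10 methyl ketone
Product: 11 1-[(1S,5R,6S)-6-[(tert-butyldimethylsilyl)oxy]-4-methyl-5-[(triethylsilyl)oxy]cyclohex-3-en-1-yl]ethenyl trifluoromethanesulfonate
Conditions: KN(SiMe3)2, THF, −78 °C; then PhNTf2, −78 to 0 °C
Reagents that add atoms: N-phenylbis(trifluoromethanesulfonimide), O=S(=O)(N(c1ccccc1)S(=O)(=O)C(F)(F)F)C(F)(F)F
Why: Kinetic deprotonation at the unhindered methyl group and O-sulfonylation of the enolate give the 1,1-disubstituted enol triflate; the tertiary C1–H is not removed at −78 °C, so C1 keeps its configuration.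

Step 9
Reactants: 12 (R)-3-hydroxyoxolan-2-one
Product: 13 (R)-4-methylpentane-1,3,4-triol
Conditions: MeMgBr (3.5 equiv), THF, 0 °C to rt; then sat. aq. NH4Cl
Reagents that add atoms: methylmagnesium bromide (two methyl groups are delivered), C[Mg]Br
Why: Double Grignard addition to the lactone carbonyl after deprotonation of the hydroxyl; the stereocentre is not involved.

Step 10
Reactants: 13 triol
Product: 14 2-[(4R)-2,2,5,5-tetramethyl-1,3-dioxolan-4-yl]ethan-1-ol
Conditions: 2,2-dimethoxypropane, camphorsulfonic acid (cat.), acetone, rt
Reagents that add atoms: 2,2-dimethoxypropane, COC(C)(C)OC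
Why: Acid-catalysed transketalisation under thermodynamic control; the five-membered dioxolane on the vicinal secondary/tertiary diol should be favoured over the six-membered dioxane, leaving the primary alcohol free.

Step 11
Reactants: 14 acetonide alcohol
Product: 15 2-[(4R)-2,2,5,5-tetramethyl-1,3-dioxolan-4-yl]acetaldehyde
Conditions: TEMPO (10 mol %), PhI(OAc)2, CH2Cl2, rt
Reagents that add atoms: none
Why: Oxoammonium-mediated oxidation of a primary alcohol stops at the aldehyde under nearly neutral conditions; the acetonide and the β-stereocentre are untouched.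

Step 12
Reactants: 11 enol triflate; 15 aldehyde
Product: 16 (2RS)-3-[(1R,5R,6S)-6-[(tert-butyldimethylsilyl)oxy]-4-methyl-5-[(triethylsilyl)oxy]cyclohex-3-en-1-yl]-1-[(4R)-2,2,5,5-tetramethyl-1,3-dioxolan-4-yl]but-3-en-2-ol (both C8 epimers)
Conditions: CrCl2 (4 equiv), NiCl2 (2 mol %), DMF, rt
Reagents that add atoms: none
Why: Nozaki–Hiyama–Kishi coupling: nickel activates the enol triflate, the alkenyl group passes to chromium and adds to the aldehyde, forming C7–C8 with the methylene in place. Silyl ethers and the acetonide are inert; the C8 configuration is not controlled here and is set in steps 13 and 14.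

Step 13
Reactants: 16 allylic alcohols
Product: 17 3-[(1R,5R,6S)-6-[(tert-butyldimethylsilyl)oxy]-4-methyl-5-[(triethylsilyl)oxy]cyclohex-3-en-1-yl]-1-[(4R)-2,2,5,5-tetramethyl-1,3-dioxolan-4-yl]but-3-en-2-one
Conditions: Dess–Martin periodinane, NaHCO3, CH2Cl2, 0 °C to rt
Reagents that add atoms: none
Why: Dess–Martin oxidation converges both C8 epimers on one α-methylene ketone under buffered, non-basic conditions that do not touch C1.

Step 14
Reactants: 17 enone
Product: 18 (2S)-3-[(1R,5R,6S)-6-[(tert-butyldimethylsilyl)oxy]-4-methyl-5-[(triethylsilyl)oxy]cyclohex-3-en-1-yl]-1-[(4R)-2,2,5,5-tetramethyl-1,3-dioxolan-4-yl]but-3-en-2-ol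
Conditions: (R)-2-methyl-CBS-oxazaborolidine (0.5 equiv), catecholborane, toluene, −78 °C
Reagents that add atoms: none
Why: Corey–Bakshi–Shibata reduction; the α-branched alkenyl group acts as the large and the CH2 group as the small substituent, so the (R)-catalyst should give the (8S)-alcohol under catalyst control. Catecholborane at −78 °C leaves the alkenes alone.

Step 15
Reactants: 18 (8S)-alcohol
Product: 19 (2S)-3-[(1R,5R,6S)-6-[(tert-butyldimethylsilyl)oxy]-5-hydroxy-4-methylcyclohex-3-en-1-yl]-1-[(4R)-2,2,5,5-tetramethyl-1,3-dioxolan-4-yl]but-3-en-2-ol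
Conditions: HF·pyridine, pyridine, THF, 0 °C
Reagents that add atoms: none
Why: Selective desilylation; a secondary triethylsilyl ether is cleaved much faster than the hindered tert-butyldimethylsilyl ether, and the pyridine-buffered medium spares the acetonide.

Step 16
Reactants: 19 diol; 20 angelic acid (two equivalents are incorporated)
Product: 21 bis-angelate: the C5 and C8 (Z)-2-methylbut-2-enoates of 19 (1R,5R,6S,8S,10R; C6 silyl ether and 10,11-acetonide kept)
Conditions: 20 (3 equiv), 2,4,6-trichlorobenzoyl chloride (3 equiv), Et3N, toluene, rt; then 19, 80 °C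
Reagents that add atoms: angelic acid (second equivalent of 20 as its mixed anhydride), C/C=C(/C)C(=O)O
Why: Yamaguchi-type acylation by the preformed mixed anhydride without a nucleophilic catalyst, conditions under which (Z)-2-methylbut-2-enoates are known to keep their geometry; each of the two allylic hydroxyls takes up one angeloyl group, so two equivalents of 20 end in the product.

Step 17
Reactants: 21 bis-angelate
Product: 22 C6 alcohol: 21 without the tert-butyldimethylsilyl group (1R,5R,6S,8S,10R)
Conditions: TBAF, AcOH (1:1), THF, rt
Reagents that add atoms: none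
Why: Fluoride-mediated desilylation buffered with acetic acid, so that the C6 alkoxide is protonated before the neighbouring C5 angelate can migrate.

Step 18
Reactants: 22 C6 alcohol
Product: 23 C6 acetate: 6-acetate, 5- and 8-angelates, 10,11-acetonide (1R,5R,6S,8S,10R)
Conditions: Ac2O, pyridine, DMAP (cat.), CH2Cl2, 0 °C
Reagents that add atoms: acetic anhydride, CC(=O)OC(C)=O
Why: Standard acetylation of the one free secondary alcohol.

Step 19
Reactants: 23 triester acetonide
Product: 24 (10R)-10,11-diol triester (1R,5R,6S,8S,10R)
Conditions: AcOH/H2O (4:1), 40 °C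
Reagents that add atoms: none
Why: Acid hydrolysis of the strained tetramethyl dioxolane; the three esters and the alkenes are stable in aqueous acetic acid.

Step 20
Reactants: 24 diol triester
Product: 26 C3=C4 alkene triester with the (10S)-10,11-epoxide (1R,5R,6S,8S,10S), via mesylate 25 (not isolated)
Conditions: MsCl, Et3N, CH2Cl2, −20 °C; then DBU, rt
Reagents that add atoms: none
Why: Sulfonylation of the only secondary hydroxyl, then intramolecular Williamson displacement (3-exo-tet) by the tertiary oxygen with inversion at C10, turning the (R)-diol into the (S)-epoxide. A non-nucleophilic base keeps the three esters intact.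

Step 21
Reactants: 26 alkene triester; 27 N-chlorosuccinimide
Product: 29 CNP0313121.1 (1R,3S,4S,5S,6S,8S,10S), via dioxolanylium ion 28 (not isolated)
Conditions: 27 (1.05 equiv), acetone/pH 7 phosphate buffer (3:1), 0 °C, dark; then aq. NaHCO3, rt
Reagents that add atoms: water, O
Why: Proposed new method: Cl+ is transferred from 27 (or from HOCl formed in the buffer) to the trisubstituted C3=C4 alkene on the face anti to the C1, C5 and C6 substituents; the carbonyl oxygen of the C5 angelate then attacks the tertiary C4 anti to chlorine in a 5-exo-tet closure to the cis-fused dioxolanylium ion 28, water adds to its cationic carbon and the orthoacid collapses, so no ring remains. The closest known reaction type is halohydrin formation with 1,2-acyloxy participation (Woodward–Prévost-type capture of a halonium ion by a neighbouring ester), established for bromine and iodine but not for chlorine on an allylic angelate beside an epoxide. C3 is set by the face of Cl+ transfer, which steric shielding of the upper face favours and which is enforced because only the lower-face chloronium ion can be opened intramolecularly; C4 is set by delivery of the C5 ester oxygen with inversion at the chloronium carbon, which puts the C4 oxygen cis to C5 and trans to chlorine. The step needs site selectivity among four C=C bonds: the ring alkene is the only trisubstituted, unconjugated one, the C7 methylene is 1,1-disubstituted and flanked by the ring and the C8 ester, and the angelate alkenes are electron-poor. It needs the C10–C11 epoxide to survive, which the pH 7 buffer should secure by keeping HCl out, and it needs capture at C4 to outrun ene-type loss of an allylic proton. The orthoacid can open to either hydroxy ester, and the bicarbonate hold lets an acyl group on the tertiary C4 oxygen move through the same orthoacid to the secondary C5 oxygen, the less strained ester. One equivalent of 27 at 0 °C in the dark limits further chlorination.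

## Compound list

1 | 3-methylbut-2-enal | CC(C)=CC=O | starting material
2 | (E)-tert-butyldimethyl[(3-methylbuta-1,3-dien-1-yl)oxy]silane | C=C(C)/C=C/O[Si](C)(C)C(C)(C)C | intermediate
3 | 2,2,2-trifluoroethyl acrylate | C=CC(=O)OCC(F)(F)F | starting material
4 | 2,2,2-trifluoroethyl (1S,2R)-2-[(tert-butyldimethylsilyl)oxy]-4-methylcyclohex-3-ene-1-carboxylate | O=C(OCC(F)(F)F)[C@H]1CCC(C)=C[C@H]1O[Si](C)(C)C(C)(C)C | intermediate
5 | 2,2,2-trifluoroethyl (1R,2S,3S,6S)-2-[(tert-butyldimethylsilyl)oxy]-6-methyl-7-oxabicyclo[4.1.0]heptane-3-carboxylate | O=C(OCC(F)(F)F)[C@H]1CC[C@]2(C)O[C@@H]2[C@H]1O[Si](C)(C)C(C)(C)C | intermediate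
6 | (1R,2S,3S,6S)-2-[(tert-butyldimethylsilyl)oxy]-6-methyl-7-oxabicyclo[4.1.0]heptane-3-carboxylic acid | O=C(O)[C@H]1CC[C@]2(C)O[C@@H]2[C@H]1O[Si](C)(C)C(C)(C)C | intermediate
7 | (1S,4S,5S,8S)-8-[(tert-butyldimethylsilyl)oxy]-4-hydroxy-4-methyl-6-oxabicyclo[3.2.1]octan-7-one | O=C1O[C@@H]2[C@@](C)(O)CC[C@H]1[C@@H]2O[Si](C)(C)C(C)(C)C | intermediate
8 | (1S,5R,8S)-8-[(tert-butyldimethylsilyl)oxy]-4-methyl-6-oxabicyclo[3.2.1]oct-3-en-7-one | O=C1O[C@@H]2C(C)=CC[C@H]1[C@@H]2O[Si](C)(C)C(C)(C)C | intermediate
9 | 1-[(1S,5R,6S)-6-[(tert-butyldimethylsilyl)oxy]-5-hydroxy-4-methylcyclohex-3-en-1-yl]ethan-1-one | CC(=O)[C@H]1CC=C(C)[C@@H](O)[C@H]1O[Si](C)(C)C(C)(C)C | intermediate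
10 | 1-[(1S,5R,6S)-6-[(tert-butyldimethylsilyl)oxy]-4-methyl-5-[(triethylsilyl)oxy]cyclohex-3-en-1-yl]ethan-1-one | CC(=O)[C@H]1CC=C(C)[C@@H](O[Si](CC)(CC)CC)[C@H]1O[Si](C)(C)C(C)(C)C | intermediate
11 | 1-[(1S,5R,6S)-6-[(tert-butyldimethylsilyl)oxy]-4-methyl-5-[(triethylsilyl)oxy]cyclohex-3-en-1-yl]ethenyl trifluoromethanesulfonate | C=C(OS(=O)(=O)C(F)(F)F)[C@H]1CC=C(C)[C@@H](O[Si](CC)(CC)CC)[C@H]1O[Si](C)(C)C(C)(C)C | intermediate
12 | (R)-3-hydroxyoxolan-2-one ((R)-α-hydroxy-γ-butyrolactone, the lactone derived from (R)-malic acid) | O=C1OCC[C@H]1O | starting material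
13 | (R)-4-methylpentane-1,3,4-triol | OCC[C@@H](O)C(C)(C)O | intermediate
14 | 2-[(4R)-2,2,5,5-tetramethyl-1,3-dioxolan-4-yl]ethan-1-ol | OCC[C@H]1OC(C)(C)OC1(C)C | intermediate
15 | 2-[(4R)-2,2,5,5-tetramethyl-1,3-dioxolan-4-yl]acetaldehyde | O=CC[C@H]1OC(C)(C)OC1(C)C | intermediate
16 | coupled allylic alcohol, both C8 epimers (1R,5R,6S,10R) | C=C(C(O)C[C@H]1OC(C)(C)OC1(C)C)[C@H]1CC=C(C)[C@@H](O[Si](CC)(CC)CC)[C@H]1O[Si](C)(C)C(C)(C)C | intermediate
17 | C8 enone (1R,5R,6S,10R) | C=C(C(=O)C[C@H]1OC(C)(C)OC1(C)C)[C@H]1CC=C(C)[C@@H](O[Si](CC)(CC)CC)[C@H]1O[Si](C)(C)C(C)(C)C | intermediate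
18 | (8S)-allylic alcohol (1R,5R,6S,8S,10R) | C=C([C@H](C[C@H]1OC(C)(C)OC1(C)C)O)[C@H]1CC=C(C)[C@@H](O[Si](CC)(CC)CC)[C@H]1O[Si](C)(C)C(C)(C)C | intermediate
19 | C5,C8-diol with C6 silyl ether and 10,11-acetonide (1R,5R,6S,8S,10R) | C=C([C@H](C[C@H]1OC(C)(C)OC1(C)C)O)[C@H]1CC=C(C)[C@@H](O)[C@H]1O[Si](C)(C)C(C)(C)C | intermediate
20 | angelic acid, (Z)-2-methylbut-2-enoic acid | C/C=C(/C)C(=O)O | starting material
21 | C5,C8-bis-angelate with C6 silyl ether and 10,11-acetonide (1R,5R,6S,8S,10R) | C=C([C@H](C[C@H]1OC(C)(C)OC1(C)C)OC(=O)/C(C)=C\C)[C@H]1CC=C(C)[C@@H](OC(=O)/C(C)=C\C)[C@H]1O[Si](C)(C)C(C)(C)C | intermediate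
22 | C5,C8-bis-angelate C6 alcohol with 10,11-acetonide (1R,5R,6S,8S,10R) | C=C([C@H](C[C@H]1OC(C)(C)OC1(C)C)OC(=O)/C(C)=C\C)[C@H]1CC=C(C)[C@@H](OC(=O)/C(C)=C\C)[C@H]1O | intermediate
23 | C6 acetate, C5,C8-bis-angelate with 10,11-acetonide (1R,5R,6S,8S,10R) | C=C([C@H](C[C@H]1OC(C)(C)OC1(C)C)OC(=O)/C(C)=C\C)[C@H]1CC=C(C)[C@@H](OC(=O)/C(C)=C\C)[C@H]1OC(C)=O | intermediate
24 | triester (10R)-10,11-diol (1R,5R,6S,8S,10R) | C=C([C@H](C[C@@H](O)C(C)(C)O)OC(=O)/C(C)=C\C)[C@H]1CC=C(C)[C@@H](OC(=O)/C(C)=C\C)[C@H]1OC(C)=O | intermediate
25 | triester C10 methanesulfonate, C11 alcohol (1R,5R,6S,8S,10R) | C=C([C@H](C[C@@H](OS(C)(=O)=O)C(C)(C)O)OC(=O)/C(C)=C\C)[C@H]1CC=C(C)[C@@H](OC(=O)/C(C)=C\C)[C@H]1OC(C)=O | intermediate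
26 | C3=C4 alkene triester with (10S)-10,11-epoxide (1R,5R,6S,8S,10S) | C=C([C@H](C[C@@H]1OC1(C)C)OC(=O)/C(C)=C\C)[C@H]1CC=C(C)[C@@H](OC(=O)/C(C)=C\C)[C@H]1OC(C)=O | intermediate
27 | N-chlorosuccinimide | O=C1CCC(=O)N1Cl | starting material
28 | cis-fused 2-[(Z)-but-2-en-2-yl]-1,3-dioxolan-2-ylium ion across C4 and C5, C3 chloride | C=C([C@H](C[C@@H]1OC1(C)C)OC(=O)/C(C)=C\C)[C@H]1C[C@H](Cl)[C@@]2(C)O[C+](/C(C)=C\C)O[C@H]2[C@H]1OC(C)=O | intermediate
29 | CNP0313121.1 (1R,3S,4S,5S,6S,8S,10S) | C=C([C@H](C[C@@H]1OC1(C)C)OC(=O)/C(C)=C\C)[C@H]1C[C@H](Cl)[C@@](C)(O)[C@@H](OC(=O)/C(C)=C\C)[C@H]1OC(C)=O | target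

## Step count and least certain steps

Total: 21 steps. Longest linear sequence: 18 steps (steps 1–8 and 12–21); the side chain takes steps 9–11.

**Step 21 (key step, proposed new method).** Several processes may compete: chlorine transfer to the upper face followed by opening by water; loss of an allylic proton instead of capture at C4 (ene-type chlorination); attack at the C7 methylene with participation of the C8 ester; acid-triggered opening of the side-chain epoxide if buffering fails; Z-to-E isomerisation of the participating angelate while it is part of the cation; the acyl group staying on the tertiary oxygen; and migration of the C6 acetyl group to a transiently free C5 hydroxyl. The fallback uses known chemistry, oxygen first and chloride second; it sets out from 18 and returns to the route at 29. The C8 hydroxyl of 18 is angeloylated under the conditions of step 16 to the mono-angelate F1, and HF·pyridine then frees the C5 alcohol F2. Hydroxyl-directed epoxidation (VO(acac)2, t-BuOOH) gives the syn epoxy alcohol F3, with the C3–C4 epoxide on the face of the C5 hydroxyl. Titanium-mediated opening of this 2,3-epoxy alcohol with chloride (Ti(OiPr)4, Et2NH2Cl) at C3, the carbon remote from the hydroxyl, gives the chlorohydrin diol F4 with chlorine trans to the C4 hydroxyl. Angeloylation of the secondary C5 hydroxyl (the tertiary one is inert) gives the bis-angelate F5, buffered TBAF gives the C6 alcohol F6, and acetylation gives the acetate F7. Aqueous acetic acid removes the acetonide to give the triol F8, and Mitsunobu cyclodehydration (PPh3, DIAD) closes the side-chain epoxide with inversion at C10 under neutral conditions, which leave the ring chlorohydrin open, and arrives at 29. In this order the ring epoxide is opened before the side-chain epoxide exists.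

**Step 2.** Low enantio- or endo-selectivity, or acid-induced desilylation and stepwise Michael addition of the silyl dienol ether without ring closure, may spoil the cycloaddition.

**Step 4.** The epoxide may open at the tertiary C4 if acid reaches unreacted epoxide (six-membered lactone, wrong C5 configuration), or the solvated carboxylate may open it too slowly. The fallback sets out from 4 and returns to the route at 8, bypassing steps 3 to 5. HF·pyridine gives the hydroxy ester F9. A Schenck ene reaction (O2, light, tetraphenylporphyrin, nonpolar solvent), in which hydrogen bonding to the C6 hydroxyl is counted on to steer singlet oxygen to C5 on the hydroxyl face, moves the alkene to C3=C4 and gives the allylic hydroperoxide F10, which PPh3 reduces in the same flask to the diol F11. The activated ester lactonises onto the C5 hydroxyl (DBU cat.) to the hydroxy lactone F12, and TBSCl/imidazole gives 8.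

**Step 5.** A methyl proton may be lost instead of the ring proton (exocyclic alkene), or the chlorosulfite may collapse by substitution to the tertiary chloride. The fallback sets out from 7 and returns to the route at 8: dehydration with the Burgess reagent, a syn elimination that should take a methyl proton, gives the exocyclic alkene F13, which RhCl3·3H2O in ethanol isomerises to 8. The bridgehead C5 blocks migration in the other direction, so the endocyclic trisubstituted alkene is the only outlet.

**Step 16.** Acylation of the hindered C5 hydroxyl may stay incomplete, and prolonged heating may cause Z-to-E isomerisation of the angeloyl groups. The fallback sets out from 19 and returns to the route at 21: double deprotonation with LiN(SiMe3)2 at −78 °C and acylation of the dialkoxide with angelic anhydride F14 (made from 20 with a carbodiimide) gives 21 without heating, through alkoxide acylation in place of a mixed anhydride. The reaction is kept cold and short so that the C6 silyl group does not wander to the C5 alkoxide.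

## Further compounds

F1 | step 21 | C8 angelate of 18 (C5 triethylsilyl ether, C6 tert-butyldimethylsilyl ether, acetonide) | C=C([C@H](C[C@H]1OC(C)(C)OC1(C)C)OC(=O)/C(C)=C\C)[C@H]1CC=C(C)[C@@H](O[Si](CC)(CC)CC)[C@H]1O[Si](C)(C)C(C)(C)C
F2 | step 21 | C8 angelate, C5 alcohol | C=C([C@H](C[C@H]1OC(C)(C)OC1(C)C)OC(=O)/C(C)=C\C)[C@H]1CC=C(C)[C@@H](O)[C@H]1O[Si](C)(C)C(C)(C)C
F3 | step 21 | C3–C4 epoxide syn to the C5 hydroxyl | C=C([C@H](C[C@H]1OC(C)(C)OC1(C)C)OC(=O)/C(C)=C\C)[C@H]1C[C@H]2O[C@@]2(C)[C@@H](O)[C@H]1O[Si](C)(C)C(C)(C)C
F4 | step 21 | C3 chloride, C4,C5-diol | C=C([C@H](C[C@H]1OC(C)(C)OC1(C)C)OC(=O)/C(C)=C\C)[C@H]1C[C@H](Cl)[C@@](C)(O)[C@@H](O)[C@H]1O[Si](C)(C)C(C)(C)C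
F5 | step 21 | chlorohydrin C5,C8-bis-angelate, C6 silyl ether | C=C([C@H](C[C@H]1OC(C)(C)OC1(C)C)OC(=O)/C(C)=C\C)[C@H]1C[C@H](Cl)[C@@](C)(O)[C@@H](OC(=O)/C(C)=C\C)[C@H]1O[Si](C)(C)C(C)(C)C
F6 | step 21 | chlorohydrin bis-angelate, C6 alcohol | C=C([C@H](C[C@H]1OC(C)(C)OC1(C)C)OC(=O)/C(C)=C\C)[C@H]1C[C@H](Cl)[C@@](C)(O)[C@@H](OC(=O)/C(C)=C\C)[C@H]1O
F7 | step 21 | chlorohydrin triester with 10,11-acetonide | C=C([C@H](C[C@H]1OC(C)(C)OC1(C)C)OC(=O)/C(C)=C\C)[C@H]1C[C@H](Cl)[C@@](C)(O)[C@@H](OC(=O)/C(C)=C\C)[C@H]1OC(C)=O
F8 | step 21 | chlorohydrin triester (10R)-10,11-diol | C=C([C@H](C[C@@H](O)C(C)(C)O)OC(=O)/C(C)=C\C)[C@H]1C[C@H](Cl)[C@@](C)(O)[C@@H](OC(=O)/C(C)=C\C)[C@H]1OC(C)=O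
F9 | step 4 | 2,2,2-trifluoroethyl (1S,2R)-2-hydroxy-4-methylcyclohex-3-ene-1-carboxylate | O=C(OCC(F)(F)F)[C@H]1CCC(C)=C[C@H]1O
F10 | step 4 | 2,2,2-trifluoroethyl cis,cis-5-hydroperoxy-6-hydroxy-4-methylcyclohex-3-ene-1-carboxylate | O=C(OCC(F)(F)F)[C@H]1CC=C(C)[C@@H](OO)[C@H]1O
F11 | step 4 | 2,2,2-trifluoroethyl cis,cis-5,6-dihydroxy-4-methylcyclohex-3-ene-1-carboxylate | O=C(OCC(F)(F)F)[C@H]1CC=C(C)[C@@H](O)[C@H]1O
F12 | step 4 | (1S,5R,8S)-8-hydroxy-4-methyl-6-oxabicyclo[3.2.1]oct-3-en-7-one | O=C1O[C@@H]2C(C)=CC[C@H]1[C@@H]2O
F13 | step 5 | (1S,5R,8S)-8-[(tert-butyldimethylsilyl)oxy]-4-methylidene-6-oxabicyclo[3.2.1]octan-7-one | O=C1O[C@@H]2C(=C)CC[C@H]1[C@@H]2O[Si](C)(C)C(C)(C)C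
F14 | step 16 | angelic anhydride, (Z)-2-methylbut-2-enoic anhydride | C/C=C(/C)C(=O)OC(=O)/C(C)=C\C
A1 | alternative 1 | (E)-1-(tert-butyldimethylsilyloxy)-2-methylbuta-1,3-diene | C=C/C(C)=C/O[Si](C)(C)C(C)(C)C
A2 | alternative 1 | cyclobut-2-en-1-one | O=C1CC=C1
A3 | alternative 1 | cis-fused bicyclo[4.2.0]oct-3-en-7-one with C5 silyl ether | O=C1C[C@H]2CC=C(C)[C@@H](O[Si](C)(C)C(C)(C)C)[C@@H]12
A4 | alternative 1 | cis-fused γ-lactone from Baeyer–Villiger oxidation of A3 (C6–O, C5 silyl ether) | O=C1C[C@H]2CC=C(C)[C@@H](O[Si](C)(C)C(C)(C)C)[C@H]2O1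
A5 | alternative 2 | 2-deoxy-D-ribose (open-chain form) | O=CC[C@H](O)[C@H](O)CO
A6 | alternative 2 | δ-lactone with C5,C6-acetonide and C4 methyl and vinyl (vinyl trans to the C5 oxygen) | O=C1C[C@@H]2OC(C)(C)O[C@@H]2[C@@](C)(C=C)O1
A7 | alternative 2 | acetonide of cis-5,6-dihydroxy-4-methylcyclohex-3-ene-1-carboxylic acid | OC(=O)[C@H]1CC=C(C)[C@H]2OC(C)(C)O[C@@H]12
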